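**Strategy.** Ring A (C10–C1–C2–C3–C4–C5) is closed last, through its C4–C5 bond. The C3 carbinol, the C4 gem-dimethyl carbon and the C5 carbon bearing the C6 aldehyde are read as an oxidosqualene-type retron: a C3–C4 epoxide and a C5=C6 enol ether on the two arms of the spiro carbon C10. One Lewis-acid step opens the epoxide at C4, forms the hindered C4–C5 bond in a chair, sets C5 and releases both the C3 hydroxyl and the C6 aldehyde. Its precursor is the finished 7,20-lactone/bicyclo[3.2.1]octane core whose C10, derived from pentaerythritol, carries a CH=CH–OMe arm and a CH(OAc)–CH2–epoxide arm.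

Key step: step 19

Remarks:
- ent-Kaurane numbering (C1–C20) of the target is used for all intermediates. "Core lactone" means the δ-lactone C7(=O)–O–C20–C10–C9–C8 fused at C8–C9 to the bicyclo[3.2.1]octane (C8, C9, C11–C14 six-membered ring; C15–C16 two-carbon bridge; 16-methylene C17).
- Assumption: 1 and 9 are purchased (9 freshly distilled).
- Assumption: 10 and 11 are carried as C15 epimer mixtures and 23 as an E/Z mixture; their SMILES leave these elements open.

Step 1
Reactants: 1 (2,2-dimethyl-1,3-dioxane-5,5-diyl)dimethanol; 2 methyl malonyl chloride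
Product: 3 [5-(hydroxymethyl)-2,2-dimethyl-1,3-dioxan-5-yl]methyl methyl malonate
Conditions: pyridine, CH2Cl2, 0 °C (1 in threefold excess, recovered)
Reagents that add atoms: none
Why: Statistical mono-acylation of one of two equivalent primary hydroxyls by the acid chloride should give the mono-ester; no stereocentre is formed.

Step 2
Reactants: 3 mono-malonate
Product: 5 methyl 3,3-dimethyl-9-oxo-2,4,8-trioxaspiro[5.5]undec-10-ene-10-carboxylate, via malonate aldehyde 4 (not isolated)
Conditions: TEMPO (10 mol%), PhI(OAc)2, CH2Cl2, rt; then piperidine (20 mol%), 40 °C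
Reagents that add atoms: none
Why: TEMPO oxidation of the primary alcohol followed by intramolecular Knoevenagel condensation of the malonate CH2 with the neopentyl aldehyde should close the unsaturated δ-lactone (C8=C9), which can only be the ring (Z)-alkene.

Step 3
Reactants: 5 spiro dienophile; 6 buta-1,3-diene
Product: 7 (8S,9S)-cis-fused cyclohexene lactone ester (Diels–Alder adduct)
Conditions: Cu(SbF6)2/(S,S)-t-Bu-box (10 mol%), CH2Cl2, −20 °C to rt
Reagents that add atoms: none
Why: Catalytic asymmetric Diels–Alder reaction in which two-point chelation of the β-alkoxycarbonyl lactone to the C2-symmetric Cu(II)–bis(oxazoline) shields one enantiotopic face of C8=C9 (C10 is not stereogenic here) and suprafacial addition sets C8 and C9 cis; the ligand antipode is taken if the sense of induction proves opposite.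

Step 4
Reactants: 7 Diels–Alder adduct
Product: 8 (8S,9R)-cis-fused cyclohexene lactone (C8–H)
Conditions: LiCl, H2O, DMSO, 150 °C
Reagents that add atoms: none
Why: Krapcho demethoxycarbonylation (chloride attack at the ester methyl, then decarboxylation) should remove the activating ester while the neopentyl lactone C–O bond is inert; the C8 configuration is re-set in step 5.

Step 5
Reactants: 8 cis-fused lactone; 9 2-bromoacrolein
Product: 10 (8S,9S)-8-(2-bromo-1-hydroxyallyl) lactone (C15 epimers)
Conditions: LDA, THF, −78 °C; then 9; AcOH quench at −78 °C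
Reagents that add atoms: none
Why: Aldol 1,2-addition of the lithium lactone enolate should occur on the convex face (anti to C11 and ring C), creating the quaternary C8 with C14 cis to C11; C15 is left uncontrolled and is set in steps 7–8.

Step 6
Reactants: 10 bromoallylic alcohol
Product: 11 (8S,9S,13R)-15-hydroxy-16-methylene core lactone acetonide (C15 epimers)
Conditions: Bu3SnH, AIBN (cat.), benzene, 80 °C, slow addition
Reagents that add atoms: none
Why: The vinyl radical formed by bromine abstraction should cyclise 5-exo-trig onto C13 of the ring alkene, closing ring D; the axial C8 side chain can only reach one face, which fixes C13.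

Step 7
Reactants: 11 allylic alcohol mixture
Product: 12 (8S,9S,13R)-16-methylene-15-oxo core lactone acetonide
Conditions: Dess–Martin periodinane, NaHCO3, CH2Cl2, rt
Reagents that add atoms: none
Why: Dess–Martin oxidation of the allylic alcohol should give the α-methylene ketone and converge both C15 epimers.

Step 8
Reactants: 12 enone
Product: 13 (8S,9S,13R,15R)-15-hydroxy core lactone acetonide (15-OH endo and syn to C9)
Conditions: NaBH4, CeCl3·7H2O, MeOH, −78 °C
Reagents that add atoms: none
Why: Luche 1,2-reduction should deliver hydride from the exo face (the side of the one-carbon bridge C14), giving the endo 15R alcohol.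

Step 9
Reactants: 13 allylic alcohol
Product: 14 15-O-TBS core lactone acetonide
Conditions: TBSOTf, 2,6-lutidine, CH2Cl2, −78 to 0 °C
Reagents that add atoms: tert-butyldimethylsilyl triflate, CC(C)(C)[Si](C)(C)OS(=O)(=O)C(F)(F)F
Why: Silyl triflate protection of the hindered secondary alcohol should proceed without touching the acetonide at low temperature.

Step 10
Reactants: 14 acetonide
Product: 15 15-O-TBS core lactone 10,10-bis(hydroxymethyl) diol
Conditions: AcOH/THF/H2O (3:1:1), 40 °C
Reagents that add atoms: none
Why: Mild acid hydrolysis should cleave the 1,3-dioxane while the hindered secondary TBS ether survives; C10 is still not stereogenic, so lactone migration between the CH2O groups would be degenerate.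

Step 11
Reactants: 15 diol
Product: 16 (10R)-mono-TES ether (equatorial C5H2–OTES and axial C1H2–OH)
Conditions: TESCl (1.05 equiv), imidazole, CH2Cl2, −40 °C
Reagents that add atoms: chlorotriethylsilane, CC[Si](Cl)(CC)CC
Why: Site-selective silylation should occur at the equatorial CH2OH, because the axial CH2OH is 1,3-diaxial to the C14 bridge on the rigid lactone half-chair; this differentiation sets C10.

Step 12
Reactants: 16 mono-TES ether
Product: 17 (10R)-C1 aldehyde
Conditions: Dess–Martin periodinane, NaHCO3, CH2Cl2, rt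
Reagents that add atoms: none
Why: Dess–Martin oxidation of the remaining primary alcohol should give the non-enolisable neopentyl aldehyde before any acyl migration can occur.

Step 13
Reactants: 17 C1 aldehyde
Product: 18 (1S,10R)-homoallylic alcohol
Conditions: allyl-Bpin, (S)-TRIP (10 mol%), toluene, −30 °C
Reagents that add atoms: allylboronic acid pinacol ester, C=CCB1OC(C)(C)C(C)(C)O1
Why: Chiral phosphoric acid-catalysed allylboration through a closed six-membered transition state should deliver allyl to the Si face under catalyst control, setting C1 as S.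

Step 14
Reactants: 18 homoallylic alcohol
Product: 19 (1S)-1-acetate
Conditions: Ac2O, pyridine, DMAP (cat.), CH2Cl2, rt
Reagents that add atoms: acetic anhydride, CC(=O)OC(C)=O
Why: Acetylation of the only free hydroxyl should install the C1 acetate of the target regiospecifically.

Step 15
Reactants: 19 terminal alkene
Product: 20 (1S)-1-acetoxy-3-ene with a C3=C4Me2 unit
Conditions: Grubbs II (5 mol%), 2-methyl-2-butene/CH2Cl2, 40 °C
Reagents that add atoms: 2-methyl-2-butene, CC=C(C)C
Why: Cross-metathesis should convert the monosubstituted alkene into the trisubstituted one, while the hindered 1,1-disubstituted C16=C17 alkene is inert.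

Step 16
Reactants: 20 trisubstituted alkene
Product: 21 (1S,3R)-3,4-epoxide
Conditions: Shi ketone (D-fructose-derived, 30 mol%), Oxone, K2CO3, Bu4NHSO4, MeCN/dimethoxymethane/aq. buffer pH 10.5, 0 °C
Reagents that add atoms: Oxone (potassium peroxymonosulfate), OOS(=O)(=O)[O-].[K+]
Why: Shi epoxidation through the spiro transition state should give the 3R epoxide under reagent control and should prefer the electron-rich trisubstituted alkene over the hindered C16=C17 alkene.

Step 17
Reactants: 21 epoxy TES ether
Product: 22 (1S,3R,10S)-C5 aldehyde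
Conditions: (COCl)2, DMSO, CH2Cl2, −78 °C; Et3N, −78 to −20 °C
Reagents that add atoms: none
Why: Swern conditions should oxidise the primary TES ether directly to the aldehyde, leaving the secondary TBS ether, epoxide and acetate untouched.

Step 18
Reactants: 22 C5 aldehyde
Product: 23 (1S,3R,10S)-C5=C6 methyl enol ether (E/Z)
Conditions: Ph3P(CH2OMe)Cl, KHMDS, THF, −78 to 0 °C
Reagents that add atoms: (methoxymethyl)triphenylphosphonium chloride, COC[P+](c1ccccc1)(c1ccccc1)c1ccccc1.[Cl-]
Why: Wittig methoxymethylenation should add C6 and create the nucleophilic enol ether in one operation; its E/Z ratio does not matter for the next step.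

Step 19
Reactants: 23 epoxy enol ether
Product: 24 15-O-TBS ether of the target
Conditions: MeAlCl2 (2 equiv), CH2Cl2, −78 °C; then aq. NaHCO3/Rochelle salt, rt
Reagents that add atoms: water, O
Why: MeAlCl2 coordinates the epoxide oxygen, the C4–O bond ionises at the tertiary carbon and the electron-rich C5 of the enol ether attacks C4 anti to the departing oxygen; the C6 methoxycarbenium ion is hydrolysed on work-up to the aldehyde and the aluminium alkoxide to the free C3 hydroxyl. The closest known reaction type is the Lewis-acid epoxide-initiated cation–olefin (oxidosqualene-type) cyclisation with an enol-ether or enol-silane terminator. Ring A closes 6-exo-trig with respect to the enol ether and 6-endo-tet (Markovnikov) with respect to the epoxide. C1 and C3 are carried in unchanged (the C3–O bond is not broken) and lock the chair with both oxygens equatorial and C20 axial; the new C5 centre is set as 5R (H5 axial) by the equatorial placement of the C5=C6 unit in this chair, and this is also the epimer expected on equilibration of the aldehyde. The step needs C-attack at C4 rather than closure at C3, hydride shift or acetate participation; the tertiary character of C4, the high nucleophilicity of the enol ether, the six-membered chair and −78 °C should secure this.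

Step 20
Reactants: 24 15-O-TBS ether
Product: 25 target CNP0536233.1
Conditions: HF·pyridine, pyridine, THF, 0 °C to rt
Reagents that add atoms: none
Why: Buffered fluoride desilylation should free the C15 hydroxyl without acyl migration or epimerisation at C5.

**Compound list**

1 | (2,2-dimethyl-1,3-dioxane-5,5-diyl)dimethanol (pentaerythritol monoacetonide) | OCC1(CO)COC(C)(C)OC1 | starting material
2 | methyl malonyl chloride | COC(=O)CC(=O)Cl | starting material
3 | [5-(hydroxymethyl)-2,2-dimethyl-1,3-dioxan-5-yl]methyl methyl malonate | COC(=O)CC(=O)OCC1(CO)COC(C)(C)OC1 | intermediate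
4 | (5-formyl-2,2-dimethyl-1,3-dioxan-5-yl)methyl methyl malonate (not isolated) | COC(=O)CC(=O)OCC1(C=O)COC(C)(C)OC1 | intermediate
5 | methyl 3,3-dimethyl-9-oxo-2,4,8-trioxaspiro[5.5]undec-10-ene-10-carboxylate | COC(=O)C1=CC2(COC(C)(C)OC2)COC1=O | intermediate
6 | buta-1,3-diene | C=CC=C | starting material
7 | methyl (4a′S,8a′S)-2,2-dimethyl-1′-oxo-4a′,5′,8′,8a′-tetrahydrospiro[1,3-dioxane-5,4′-isochromane]-8a′(1′H)-carboxylate (8S,9S; C12=C13 alkene) | C1=CC[C@@H]2[C@@](C1)(C(=O)OC)C(=O)OCC23COC(C)(C)OC3 | intermediate
8 | (4a′R,8a′S)-2,2-dimethyl-4a′,5′,8′,8a′-tetrahydrospiro[1,3-dioxane-5,4′-isochroman]-1′-one (cis-fused, C8–H) | C1=CC[C@@H]2[C@H](C1)C(=O)OCC23COC(C)(C)OC3 | intermediate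
9 | 2-bromoacrolein (2-bromoprop-2-enal) | C=C(Br)C=O | starting material
10 | (4a′S,8a′S)-8a′-(2-bromo-1-hydroxyallyl)-2,2-dimethyl-4a′,5′,8′,8a′-tetrahydrospiro[1,3-dioxane-5,4′-isochroman]-1′-one (C15 epimers) | C1=CC[C@@H]2[C@@](C1)(C(O)C(Br)=C)C(=O)OCC23COC(C)(C)OC3 | intermediate
11 | (8S,9S,13R)-15-hydroxy-16-methylene core lactone, C10 spiro-acetonide (C15 epimers) | C=C1[C@@H]2CC[C@@H]3[C@](C2)(C(=O)OCC34COC(C)(C)OC4)C1O | intermediate
12 | (8S,9S,13R)-16-methylene-15-oxo core lactone, C10 spiro-acetonide | C=C1[C@@H]2CC[C@@H]3[C@](C2)(C(=O)OCC34COC(C)(C)OC4)C1=O | intermediate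
13 | (8S,9S,13R,15R)-15-hydroxy-16-methylene core lactone, C10 spiro-acetonide (15-OH endo) | C=C1[C@@H]2CC[C@@H]3[C@](C2)(C(=O)OCC34COC(C)(C)OC4)[C@@H]1O | intermediate
14 | 15-O-TBS ether of 13 | C=C1[C@@H]2CC[C@@H]3[C@](C2)(C(=O)OCC34COC(C)(C)OC4)[C@@H]1O[Si](C)(C)C(C)(C)C | intermediate
15 | (8S,9S,13R,15R)-15-O-TBS core lactone with two CH2OH groups on C10 | C=C1[C@@H]2CC[C@@H]3[C@](C2)(C(=O)OCC3(CO)CO)[C@@H]1O[Si](C)(C)C(C)(C)C | intermediate
16 | (8S,9S,10R,13R,15R)-mono-TES ether: equatorial C5H2–OTES, axial C1H2–OH | C=C1[C@@H]2CC[C@@H]3[C@](C2)(C(=O)OC[C@]3(CO[Si](CC)(CC)CC)CO)[C@@H]1O[Si](C)(C)C(C)(C)C | intermediate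
17 | (10R)-C1 aldehyde (C5H2–OTES) | C=C1[C@@H]2CC[C@@H]3[C@](C2)(C(=O)OC[C@]3(CO[Si](CC)(CC)CC)C=O)[C@@H]1O[Si](C)(C)C(C)(C)C | intermediate
18 | (1S,10R)-homoallylic alcohol (C1–OH, C2H2–C3H=CH2) | C=C1[C@@H]2CC[C@@H]3[C@](C2)(C(=O)OC[C@]3(CO[Si](CC)(CC)CC)[C@@H](O)CC=C)[C@@H]1O[Si](C)(C)C(C)(C)C | intermediate
19 | (1S)-1-acetate of 18 | C=C1[C@@H]2CC[C@@H]3[C@](C2)(C(=O)OC[C@]3(CO[Si](CC)(CC)CC)[C@@H](OC(C)=O)CC=C)[C@@H]1O[Si](C)(C)C(C)(C)C | intermediate
20 | (1S)-1-acetoxy-3-ene (C3=C4Me2) | C=C1[C@@H]2CC[C@@H]3[C@](C2)(C(=O)OC[C@]3(CO[Si](CC)(CC)CC)[C@@H](OC(C)=O)CC=C(C)C)[C@@H]1O[Si](C)(C)C(C)(C)C | intermediate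
21 | (1S,3R)-1-acetoxy-3,4-epoxide (C5H2–OTES) | C=C1[C@@H]2CC[C@@H]3[C@](C2)(C(=O)OC[C@]3(CO[Si](CC)(CC)CC)[C@@H](OC(C)=O)C[C@@H]4C(C)(C)O4)[C@@H]1O[Si](C)(C)C(C)(C)C | intermediate
22 | (1S,3R,10S)-C5 aldehyde | C=C1[C@@H]2CC[C@@H]3[C@](C2)(C(=O)OC[C@]3(C=O)[C@@H](OC(C)=O)C[C@@H]4C(C)(C)O4)[C@@H]1O[Si](C)(C)C(C)(C)C | intermediate
23 | (1S,3R,10S)-C5=C6 methyl enol ether (E/Z mixture) | C=C1[C@@H]2CC[C@@H]3[C@](C2)(C(=O)OC[C@]3(C=COC)[C@@H](OC(C)=O)C[C@@H]4C(C)(C)O4)[C@@H]1O[Si](C)(C)C(C)(C)C | intermediate
24 | 15-O-TBS ether of the target (1S,3R,5R,8S,9S,10S,13R,15R) | C=C1[C@@H]2CC[C@@H]3[C@](C2)(C(=O)OC[C@]32[C@@H](OC(C)=O)C[C@@H](O)C(C)(C)[C@H]2C=O)[C@@H]1O[Si](C)(C)C(C)(C)C | intermediate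
25 | CNP0536233.1: (1S,3R,5R,8S,9S,10S,13R,15R)-1-acetoxy-3,15-dihydroxy-6-oxo-6,7-secokaur-16-en-7,20-olide | C=C1[C@@H]2CC[C@@H]3[C@](C2)(C(=O)OC[C@]32[C@@H](OC(C)=O)C[C@@H](O)C(C)(C)[C@H]2C=O)[C@@H]1O | target

**Step count and risks**

Total step count: 20. Longest linear sequence: 20 steps (from 1).

Steps most likely to fail:

1. Step 19 (key cyclisation). The developing C4 cation may be diverted by a 1,2-hydride shift to a C3 ketone, by participation of the C1 acetate or by closure at C3, or C5 may form with poor facial selectivity. The fallback replaces the cationic closure by a radical one, sets out from 22 and comes back at 24. Takai–Utimoto olefination of 22 (CrCl2, LiI, Cl2CH-Bpin, THF) should give the (E)-vinyl boronate F1. Titanocene(III) chloride (Cp2TiCl2, Mn, collidine hydrochloride, THF; Nugent–RajanBabu opening) should cleave the epoxide homolytically at C4, and the tertiary radical should add 6-exo to the boron-substituted alkene to give, after reduction and protonation, the ring-A boronate F2 with the free C3 hydroxyl. Oxidation with NaBO3 should give the C6 primary alcohol F3, and TEMPO/PhI(OAc)2 should oxidise only this primary alcohol to 24.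

2. Step 3 (asymmetric Diels–Alder). The hindered neopentyl dienophile may react sluggishly with butadiene under the chiral catalyst, or enantiofacial discrimination may be poor. The fallback uses resolution instead of catalysis, sets out from 5 and comes back at 7. A racemic Diels–Alder reaction promoted by an achiral Lewis acid (Et2AlCl or ZnBr2, CH2Cl2) should give 7 together with its enantiomer ent-7 F4, and preparative chromatography on a chiral stationary phase should deliver 7.

3. Step 5 (aldol with 2-bromoacrolein). The enal may polymerise or undergo conjugate addition, or the hindered aldolate may revert by retro-aldol. The fallback sets out from 8 and comes back at 11. C-alkylation of the same enolate with 2,3-dibromopropene (LDA, THF, −78 °C) should give the 2-bromoallyl lactone F5. Radical cyclisation (Bu3SnH, AIBN) should give the 16-methylene tricycle F6, and allylic oxidation at C15 (SeO2 cat., t-BuOOH) should give 11, which steps 7–8 then correct at C15.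

Further compounds

F1 | step 19 | (E)-C5=C6 vinyl pinacol boronate from 22 | C=C1[C@@H]2CC[C@@H]3[C@](C2)(C(=O)OC[C@]3(/C=C/B4OC(C)(C)C(C)(C)O4)[C@@H](OC(C)=O)C[C@@H]4C(C)(C)O4)[C@@H]1O[Si](C)(C)C(C)(C)C
F2 | step 19 | ring-A closed C6H2–Bpin boronate with free C3–OH | C=C1[C@@H]2CC[C@@H]3[C@](C2)(C(=O)OC[C@]32[C@@H](OC(C)=O)C[C@@H](O)C(C)(C)[C@H]2CB2OC(C)(C)C(C)(C)O2)[C@@H]1O[Si](C)(C)C(C)(C)C
F3 | step 19 | ring-A closed C6 primary alcohol (3,6-diol) | C=C1[C@@H]2CC[C@@H]3[C@](C2)(C(=O)OC[C@]32[C@@H](OC(C)=O)C[C@@H](O)C(C)(C)[C@H]2CO)[C@@H]1O[Si](C)(C)C(C)(C)C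
F4 | step 3 | ent-7 (enantiomer of the Diels–Alder adduct) | C1=CC[C@H]2[C@](C1)(C(=O)OC)C(=O)OCC23COC(C)(C)OC3
F5 | step 5 | (8R,9S)-8-(2-bromoallyl) cis-fused lactone | C1=CC[C@@H]2[C@@](C1)(CC(Br)=C)C(=O)OCC23COC(C)(C)OC3
F6 | step 5 | (8R,9S,13R)-16-methylene core lactone acetonide with C15H2 | C=C1[C@@H]2CC[C@@H]3[C@](C2)(C(=O)OCC34COC(C)(C)OC4)C1
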